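**Assumption:** the C1 lactol centre equilibrates through the open hydroxy-aldehyde, and the (1S) anomer (OH trans to C11) is taken as the equilibrium form. Xenicane numbering is used for atom labels throughout.

## Retrosynthetic overview
1. The target comes from its 9-hydroxy lactol by diacetylation and selective anomeric deacetylation. The nine-membered ring is formed last, by closing C9–C10 in a visible-light Ni/photoredox allylation of an enal.
2. The seco enal/allyl sulfone comes from DIBAL reduction of a δ-lactone/Weinreb amide. C11a–C11 is made by anti-selective Michael addition of the lactone enolate to (phenylsulfonyl)allene.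
3. The δ-lactone (pyran ring, formed first) comes from 1,2-reduction and lactonisation of a (2E,4E)-dienal ester. C12–C13 is made by a Heck reaction, and the C3 oxygen by allylic oxidation of the isopropenyl group.
4. C7=C8 is made by HWE olefination. The C1 and C7 carbonyls come from ozonolysis of the ring alkene of (S)-limonene, which supplies C4a and 10 of the 20 skeleton carbons.
5. Stereocontrol runs C4a (bought) → C11a (lactone alkylation) → C9 (macrocyclisation) → C1 (anomeric equilibrium).

## Route

**Step 1**
Reactants: 1, (S)-(−)-limonene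
Product: 2, (3S)-6-oxo-3-(prop-1-en-2-yl)heptanal
Conditions: O3 (1.0 equiv, Sudan III end-point), CH2Cl2/MeOH, −78 °C; then Me2S
Reagents that add atoms: ozone, [O-][O+]=O
Why: Chemoselective ozonolysis works because the trisubstituted ring alkene is much more electron-rich than the 1,1-disubstituted isopropenyl group, and the bought stereocentre (future C4a) is untouched.

**Step 2**
Reactants: 2
Product: 3, methyl (3S)-6-oxo-3-(prop-1-en-2-yl)heptanoate
Conditions: PDC, MeOH, DMF, rt
Reagents that add atoms: methanol, CO
Why: Oxidative esterification (Cr(VI) oxidation of the methyl hemiacetal) is neutral, so it spares the ketone and alkene and avoids aldol cyclisation of the keto-aldehyde.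

**Step 3**
Reactants: 3; 4, diethyl {2-[methoxy(methyl)amino]-2-oxoethyl}phosphonate
Product: 5, methyl (3S,6E)-8-[methoxy(methyl)amino]-6-methyl-8-oxo-3-(prop-1-en-2-yl)oct-6-enoate
Conditions: NaH, THF, 0 → 50 °C; the minor Z isomer (expected about 5:1 E:Z) is removed by chromatography
Reagents that add atoms: 4, CCOP(=O)(CC(=O)N(C)OC)OCC
Why: Horner–Wadsworth–Emmons olefination of the methyl ketone places the amide trans to the longer chain, giving E C7=C8, and the stabilised anion does not attack the ester.

**Step 4**
Reactants: 5
Product: 6, methyl (3S,6E)-3-(3-oxoprop-1-en-2-yl)-8-[methoxy(methyl)amino]-6-methyl-8-oxooct-6-enoate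
Conditions: SeO2 (1.5 equiv), wet 1,4-dioxane, 80 °C
Reagents that add atoms: selenium dioxide, O=[Se]=O
Why: Riley allylic oxidation (ene, then [2,3] shift) converts the isopropenyl CH3 into the α-substituted acrolein (C3 = CHO), and the electron-poor enamide alkene is inert.

**Step 5**
Reactants: 7, 2-methylbut-3-yn-2-ol
Product: 8, (E)-4-iodo-2-methylbut-3-en-2-ol
Conditions: Bu3SnH, PdCl2(PPh3)2 (2 mol %), THF, 0 °C; then I2
Reagents that add atoms: iodine, II
Why: Pd-catalysed syn-hydrostannation puts tin on the unhindered terminus, and iododestannylation proceeds with retention to give the E-vinyl iodide.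

**Step 6**
Reactants: 6; 8
Product: 9, methyl (3S,6E)-3-[(1E,3E)-1-formyl-5-hydroxy-5-methylhexa-1,3-dien-1-yl]-8-[methoxy(methyl)amino]-6-methyl-8-oxooct-6-enoate
Conditions: Pd(OAc)2 (10 mol %), n-Bu4NCl, NaHCO3, DMF, 45 °C
Reagents that add atoms: 8, CC(C)(O)/C=C/I
Why: In this Mizoroki–Heck reaction (Jeffery conditions) the vinyl-Pd adds to the CH2 terminus (C12) and β-H elimination gives the fully conjugated dienal, in which C13 sits trans to CHO (cis to C4a) as in all 2-alkyl-2-enals, while C13=C14 keeps the E geometry of 8.

**Step 7**
Reactants: 9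
Product: 10, (4S,5E)-5-[(2E)-4-hydroxy-4-methylpent-2-en-1-ylidene]-4-{(3E)-5-[methoxy(methyl)amino]-3-methyl-5-oxopent-3-en-1-yl}oxan-2-one
Conditions: NaBH4, CeCl3·7H2O, MeOH, −40 °C; work-up; then DBU (10 mol %), PhMe, 50 °C (−MeOH), telescoped
Reagents that add atoms: none
Why: Luche 1,2-reduction of the dienal followed by transesterifying lactonisation closes the pyran ring (O2–C1) without touching the alkene geometries, the Weinreb amide or C4a.

**Step 8**
Reactants: 11, sodium benzenesulfinate; 12, propargyl bromide
Product: 13, (phenylsulfonyl)propa-1,2-diene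
Conditions: DMF, rt; then Et3N (cat.), CH2Cl2
Reagents that add atoms: 11, [Na+].[O-]S(=O)c1ccccc1; 12, C#CCBr
Why: S-alkylation of the sulfinate is followed by base-catalysed propargyl-to-allenyl sulfone isomerisation.

**Step 9**
Reactants: 10; 13
Product: 14, (3R,4S,5E)-lactone carrying a 3-(phenylsulfonyl)prop-1-en-2-yl group at C3 of the oxan-2-one (= C11a)
Conditions: LiHMDS (2.1 equiv), THF, −78 °C; 13 (1.1 equiv), −78 °C; AcOH quench at −78 °C
Reagents that add atoms: 13, C=C=CS(=O)(=O)c1ccccc1
Why: The lactone enolate adds in Michael fashion to the central allene carbon, and because the C5 chain is held pseudo-axial by A1,3 strain with the E-alkylidene the electrophile enters anti, giving trans C4a/C11a (11aR); cold α-protonation of the sulfonyl carbanion then leaves the 2-substituted allyl sulfone (C11=C19, C10H2SO2Ph).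

**Step 10**
Reactants: 14
Product: 15, (2E)-5-{(2S,3R,4S,5E)-2-hydroxy-5-[(2E)-4-hydroxy-4-methylpent-2-en-1-ylidene]-3-[3-(phenylsulfonyl)prop-1-en-2-yl]oxan-4-yl}-3-methylpent-2-enal
Conditions: DIBAL-H (4 equiv), CH2Cl2, −78 °C; Rochelle salt
Reagents that add atoms: none
Why: One DIBAL reduction converts the Weinreb amide to the enal and the lactone to the lactol, because both tetrahedral aluminium intermediates survive at −78 °C; the sulfone and alkenes are inert and C1 equilibrates.

**Step 11 (key step)**
Reactants: 15
Product: 16, 9-O-deacetylasterolaurin D (1S,4aS,9R,11aR)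
Conditions: [Ru(bpy)3](PF6)2 (2 mol %), NiBr2·glyme (20 mol %), 1,10-phenanthroline (30 mol %), i-Pr2NEt (5 equiv), degassed MeCN, 455 nm LEDs, 25 °C; 15 added by syringe pump over 12 h (final 1 mM)
Reagents that add atoms: none
Why: Proposed new method: an intramolecular desulfonylative Ni/photoredox Barbier-type allylation in which photogenerated Ni(0) inserts into the allylic C–SO2Ph bond (allyl sulfones are established π-allyl precursors), Ru(I) reduces the π-allyl-Ni(II) sulfinate to a nucleophilic allyl-Ni(I) whose two termini are equivalent, and this adds 1,2 to the tethered enal through a closed six-membered transition state, forming C9–C10 and the nine-membered ring; the enal is s-trans (A1,3 strain with C18) and C10 can reach only its inner Re face in the crown conformer imposed by the trans C4a/C11a centres (the conformer that makes caryophyllene-type E-cyclononenes react on one outer alkene face), giving 9R; Ni turns over near −1.2 V, so enal, diene and lactol should be untouched, and the low triplet energy of Ru(bpy)3 avoids sensitised diene isomerisation; the closest known reactions are intermolecular Ni/photoredox allylation of aldehydes with allyl acetates and Pd/Et2Zn umpolung of allyl sulfones.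

**Step 12**
Reactants: 16
Product: 17, asterolaurin D 1-O-acetate (1,9-diacetate)
Conditions: Ac2O (2.5 equiv), pyridine, DMAP (5 mol %), CH2Cl2, 0 °C
Reagents that add atoms: acetic anhydride, CC(=O)OC(C)=O
Why: Standard acylation acetylates the secondary C9 alcohol and the lactol, while the tertiary C15 alcohol is too hindered to react at 0 °C.

**Step 13**
Reactants: 17
Product: 18, asterolaurin D
Conditions: N2H4·HOAc (1.2 equiv), DMF, 0 °C → rt
Reagents that add atoms: none
Why: Selective anomeric deacetylation works because the acetal-type ester is far more electrophilic than the C9 allylic acetate, and the freed lactol settles to the (1S) anomer.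

## Compound list
1 | (S)-(−)-limonene | CC1=CC[C@H](CC1)C(C)=C | starting material
2 | (3S)-6-oxo-3-(prop-1-en-2-yl)heptanal | CC(=O)CC[C@@H](CC=O)C(C)=C | intermediate
3 | methyl (3S)-6-oxo-3-(prop-1-en-2-yl)heptanoate | CC(=O)CC[C@@H](CC(=O)OC)C(C)=C | intermediate
4 | diethyl {2-[methoxy(methyl)amino]-2-oxoethyl}phosphonate | CCOP(=O)(CC(=O)N(C)OC)OCC | starting material
5 | E-Weinreb enamide ester | CON(C)C(=O)/C=C(\C)CC[C@@H](CC(=O)OC)C(C)=C | intermediate
6 | α-substituted acrolein | CON(C)C(=O)/C=C(\C)CC[C@@H](CC(=O)OC)C(=C)C=O | intermediate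
7 | 2-methylbut-3-yn-2-ol | CC(C)(O)C#C | starting material
8 | (E)-4-iodo-2-methylbut-3-en-2-ol | CC(C)(O)/C=C/I | intermediate
9 | (1E,3E)-dienal ester | CON(C)C(=O)/C=C(\C)CC[C@@H](CC(=O)OC)/C(=C\C=C\C(C)(C)O)C=O | intermediate
10 | dienylidene δ-lactone | CON(C)C(=O)/C=C(\C)CC[C@@H]1/C(=C\C=C\C(C)(C)O)COC(=O)C1 | intermediate
11 | sodium benzenesulfinate | [Na+].[O-]S(=O)c1ccccc1 | starting material
12 | propargyl bromide | C#CCBr | starting material
13 | (phenylsulfonyl)propa-1,2-diene | C=C=CS(=O)(=O)c1ccccc1 | intermediate
14 | trans-lactone allyl sulfone | CON(C)C(=O)/C=C(\C)CC[C@@H]1/C(=C\C=C\C(C)(C)O)COC(=O)[C@H]1C(=C)CS(=O)(=O)c2ccccc2 | intermediate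
15 | lactol enal allyl sulfone | O=C/C=C(\C)CC[C@@H]1/C(=C\C=C\C(C)(C)O)CO[C@H](O)[C@H]1C(=C)CS(=O)(=O)c2ccccc2 | intermediate
16 | 9-O-deacetylasterolaurin D | C=C1C[C@@H](O)/C=C(\C)CC[C@@H]2/C(=C\C=C\C(C)(C)O)CO[C@H](O)[C@@H]12 | intermediate
17 | asterolaurin D 1-O-acetate | C=C1C[C@@H](OC(C)=O)/C=C(\C)CC[C@@H]2/C(=C\C=C\C(C)(C)O)CO[C@H](OC(C)=O)[C@@H]12 | intermediate
18 | asterolaurin D | C=C1C[C@@H](OC(C)=O)/C=C(\C)CC[C@@H]2/C(=C\C=C\C(C)(C)O)CO[C@H](O)[C@@H]12 | target

## Summary
Total steps: 13.
Longest linear sequence: 11 (Steps 1, 2, 3, 4, 6, 7, 9, 10, 11, 12, 13).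

**Steps most likely to fail**
1. **Step 11 (proposed new macrocyclisation).**
   - Risks: slow Ni insertion into the sulfone, oligomerisation, or the wrong C9 epimer.
   - Fallback (known chemistry, different bond): close the ring at C8–C9 by a classical CrCl2/NiCl2 Nozaki–Hiyama–Kishi reaction of an (E)-C7(Me)=C8H–I vinyl iodide with a C9 aldehyde. This closure has precedent for caryophyllene-type E-cyclononenes.
   - Changes needed: a buta-2,3-dienoate replaces 13 in Step 9 (its ester becomes C9HO on DIBAL), and the methyl ketone is converted to a terminal alkyne and then carboaluminated and iodinated instead of undergoing HWE.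
2. **Step 9 (enolate addition to the allenyl sulfone).**
   - Risks: O-attack by the tertiary alkoxide, proton scrambling that erodes the trans selectivity, or isomerisation to the vinyl sulfone.
   - Fallback: make the C11a–C11 bond by cross-coupling instead of conjugate addition, using Pd-catalysed α-alkenylation of the lactone zinc enolate with 2-bromoallyl phenyl sulfone.
3. **Step 6 (Heck on the α-substituted acrolein).**
   - Risks: β-H elimination toward C4a–H, or a reductive Heck pathway.
   - Fallback: Rh(I)-catalysed 1,4-addition of the corresponding (E)-alkenyl boronate to 6, followed by Pd(II)/O2 α,β-dehydrogenation of the saturated aldehyde. This reaches the same thermodynamically E dienal 9.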